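**Plan**

- Cuts: first C3′=C4′ of the dienoic acid chain (Julia–Kocienski; C1′–C3′ and the C2′ methyl come from methyl (S)-3-hydroxy-2-methylpropanoate), then C5′=C6′ (Horner–Wadsworth–Emmons). After formal hydration of C8=C9 and closure of an 8α,13-enol ether, the last cut takes C4–C5, C9–C10 and C8–O together.
- Enabling feature: rings A and B (gem-dimethyl C4, C5–H, quaternary C10–CH3, C8–CH3) plus the C11–C13 arm and its methyl are a head-to-tail (E,E)-farnesyl chain carrying an acetone unit, so one cationic cascade on farnesylacetone builds them.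
- Forward order: farnesol is homologated to farnesylacetone; a cyclase closes ring A, ring B and a temporary dihydropyran in one step; the pyran is opened, the chain is extended by two carbons, and C8–OH is eliminated into the ring. The enal is then joined to the four-carbon sulfone, desilylated and oxidised to the acid.
- Stereochemistry: C5 and C10 come from the enzyme-enforced chair–chair fold of the all-E polyene (C8 and C9 are set too and later erased); C2′ comes from the chiral hydroxy ester; 5′E from the Horner–Wadsworth–Emmons step and 3′E from the Julia–Kocienski step.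

Key step: step 4

Remarks: decalin and arm carbons carry labdane numbers (C1–C15); the acid chain of the target is numbered C1′ (CO2H) to C8′. Assumption: the cyclase is made by routine recombinant expression and used as a cell-free extract; its preparation is not counted as a step.

**Route**

Step 1
Reactants: 1 (2E,6E)-farnesol
Product: 2 (2E,6E)-farnesyl bromide
Conditions: PBr3 (0.4 equiv), Et2O, −10 → 0 °C; used crude
Reagents that add atoms: phosphorus tribromide, BrP(Br)Br
Why: The primary allylic alcohol is activated as a bromophosphite and displaced by bromide (SN2 bromination with PBr3) at low temperature, which leaves both trisubstituted E-olefins in place.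

Step 2
Reactants: 2 (2E,6E)-farnesyl bromide; 3 ethyl acetoacetate
Product: 4 ethyl (4E,8E)-2-acetyl-5,9,13-trimethyltetradeca-4,8,12-trienoate (racemic at C2)
Conditions: 3 (1.5 equiv), NaH, THF, 0 °C; then 2, 0 °C → rt
Reagents that add atoms: none
Why: Acetoacetic ester alkylation, in which the soft sodium enolate attacks the primary allylic bromide at carbon by SN2, the excess of enolate holding back dialkylation and the new C2 centre being lost again in step 3.

Step 3
Reactants: 4 ethyl (4E,8E)-2-acetyl-5,9,13-trimethyltetradeca-4,8,12-trienoate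
Product: 6 (5E,9E)-farnesylacetone [(5E,9E)-6,10,14-trimethylpentadeca-5,9,13-trien-2-one], via β-keto acid 5 (not isolated)
Conditions: NaOH, EtOH/H2O, 50 °C; then 1 M HCl to pH 3, 40 °C
Reagents that add atoms: none
Why: Ketonic cleavage of the acetoacetic ester, that is saponification followed by decarboxylation of the β-keto acid through its cyclic six-membered transition state, under conditions too mild to hydrate or cyclize the olefins.

Step 4
Reactants: 6 (5E,9E)-farnesylacetone
Product: 7 sclareol oxide [8α,13-epoxy-14,15-dinorlabd-12-ene; (4aR,6aS,10aS,10bR)-3,4a,7,7,10a-pentamethyl-4a,5,6,6a,7,8,9,10,10a,10b-decahydro-1H-benzo[f]chromene]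
Conditions: squalene–hopene cyclase of Alicyclobacillus acidocaldarius (cell-free extract of recombinant E. coli), sodium dodecyl sulfate (0.05%), sodium citrate buffer pH 6.0, 45 °C
Reagents that add atoms: none
Why: The acidic aspartate of the cyclase protonates C3 of the terminal olefin of 6 held in a chair–chair fold, and the cascade then forms C4–C5 (ring A, 6-endo-trig), C9–C10 (ring B, 6-endo-trig) and O–C8 (the dihydropyran, six-membered, closed by the ketone oxygen adding to the C8 cation with the C13=O unit inside the new ring), after which the oxocarbenium ion loses a C12 proton to give the enol ether. The closest known reaction type is the Stork–Eschenmoser cationic polyene cyclization as squalene–hopene cyclases perform it on homofarnesol and on geranyl- and farnesylacetone. C5 and C10 arise by antiperiplanar addition across the 9E olefin of 6 (farnesylacetone numbering), which fixes the trans ring fusion, and C9 and C8 by antiperiplanar addition across the 5E olefin, which places the C11 arm and the ether oxygen both equatorial (9β-carbon, 8α-oxygen). The absolute sense (5S,10S) is set by the enzyme pocket, which admits only one of the two mirror-image chair–chair folds of the achiral chain. The step needs complete bicyclization with oxygen termination in preference to early proton loss or water capture, and this is secured by the all-E geometry, by the six-atom spacing that holds the carbonyl oxygen over C8, and by the weak basicity of the ketone, which does not quench the catalytic acid.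

Step 5
Reactants: 7 sclareol oxide
Product: 8 8α-hydroxy-14,15-dinorlabdan-13-one [4-[(1R,2R,4aS,8aS)-2-hydroxy-2,5,5,8a-tetramethyldecahydronaphthalen-1-yl]butan-2-one]
Conditions: 0.5 M HCl, THF/H2O, 0 °C → rt
Reagents that add atoms: water, O
Why: Acid-catalysed enol ether hydrolysis (C12 protonation, addition of water to the oxocarbenium ion, opening of the hemiketal) frees the methyl ketone without breaking the tertiary C8–O bond, so the open ketol, expected to dominate over its cyclic hemiketal, keeps C8 and C9 as set in step 4.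

Step 6
Reactants: 8 8α-hydroxy-14,15-dinorlabdan-13-one
Product: 9 ethyl (13E)-8α-hydroxylabd-13-en-15-oate [ethyl (2E)-5-[(1R,2R,4aS,8aS)-2-hydroxy-2,5,5,8a-tetramethyldecahydronaphthalen-1-yl]-3-methylpent-2-enoate]
Conditions: (EtO)2P(O)CH2CO2Et (3 equiv), NaH (3 equiv), THF, 0 → 50 °C; chromatography
Reagents that add atoms: triethyl phosphonoacetate, CCOC(=O)CP(=O)(OCC)OCC
Why: Horner–Wadsworth–Emmons olefination of the methyl ketone, in which reversible addition and collapse of the less crowded oxaphosphetane place the ester trans to the C12 methylene (13E), the minor geometric isomer being removed by chromatography and the hindered tertiary alkoxide remaining a spectator.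

Step 7
Reactants: 9 ethyl (13E)-8α-hydroxylabd-13-en-15-oate
Product: 10 ethyl (13E)-labda-8,13-dien-15-oate [ethyl (2E)-3-methyl-5-[(4aS,8aS)-2,5,5,8a-tetramethyl-3,4,4a,5,6,7,8,8a-octahydronaphthalen-1-yl]pent-2-enoate]
Conditions: PPh3, I2, CH2Cl2, rt
Reagents that add atoms: none
Why: Zaitsev-selective dehydration of a tertiary alcohol with PPh3/I2, in which the alkoxyphosphonium iodide ionizes to the C8 cation and loss of the C9 proton, backed by HI-mediated equilibration of less substituted isomers, gives the tetrasubstituted C8=C9 olefin, while the electron-poor enoate does not intercept the cation and C5 and C10 are untouched.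

Step 8
Reactants: 10 ethyl (13E)-labda-8,13-dien-15-oate
Product: 11 (13E)-labda-8,13-dien-15-ol [(2E)-3-methyl-5-[(4aS,8aS)-2,5,5,8a-tetramethyl-3,4,4a,5,6,7,8,8a-octahydronaphthalen-1-yl]pent-2-en-1-ol]
Conditions: i-Bu2AlH (2.5 equiv), CH2Cl2, −78 °C; aqueous KNaC4H4O6 work-up
Reagents that add atoms: none
Why: 1,2-Reduction of the conjugated ester by i-Bu2AlH stops cleanly at the allylic alcohol and does not touch the olefin geometry or the ring olefin.

Step 9
Reactants: 11 (13E)-labda-8,13-dien-15-ol
Product: 12 (13E)-labda-8,13-dien-15-al [(2E)-3-methyl-5-[(4aS,8aS)-2,5,5,8a-tetramethyl-3,4,4a,5,6,7,8,8a-octahydronaphthalen-1-yl]pent-2-enal]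
Conditions: MnO2 (activated, excess), CH2Cl2, rt
Reagents that add atoms: none
Why: MnO2 oxidises allylic alcohols selectively to enals on its surface without over-oxidation or loss of the E geometry.

Step 10
Reactants: 13 methyl (S)-3-hydroxy-2-methylpropanoate
Product: 14 methyl (2S)-3-[(tert-butyldimethylsilyl)oxy]-2-methylpropanoate
Conditions: TBSCl, imidazole, CH2Cl2, 0 °C → rt
Reagents that add atoms: tert-butyldimethylsilyl chloride, CC(C)(C)[Si](C)(C)Cl
Why: Imidazole-promoted silylation of the primary alcohol is too weakly basic to epimerise the α-centre or to cause β-elimination.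

Step 11
Reactants: 14 methyl (2S)-3-[(tert-butyldimethylsilyl)oxy]-2-methylpropanoate
Product: 15 (2R)-3-[(tert-butyldimethylsilyl)oxy]-2-methylpropan-1-ol
Conditions: i-Bu2AlH (2.2 equiv), CH2Cl2, −78 → 0 °C; aqueous KNaC4H4O6 work-up
Reagents that add atoms: none
Why: Hydride reduction of the ester to the primary alcohol leaves the stereocentre untouched, its descriptor changing from S to R only through the change in substituent priorities.

Step 12
Reactants: 15 (2R)-3-[(tert-butyldimethylsilyl)oxy]-2-methylpropan-1-ol
Product: 16 5-{[(2S)-3-[(tert-butyldimethylsilyl)oxy]-2-methylpropyl]sulfanyl}-1-phenyl-1H-tetrazole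
Conditions: 1-phenyl-1H-tetrazole-5-thiol, PPh3, DIAD, THF, 0 °C → rt
Reagents that add atoms: 1-phenyl-1H-tetrazole-5-thiol, Sc1nnnn1-c1ccccc1
Why: Mitsunobu thioetherification, in which the acidic thiol displaces the oxyphosphonium group at the primary carbon, one atom away from the stereocentre.

Step 13
Reactants: 16 5-{[(2S)-3-[(tert-butyldimethylsilyl)oxy]-2-methylpropyl]sulfanyl}-1-phenyl-1H-tetrazole
Product: 18 5-{[(2S)-3-[(tert-butyldimethylsilyl)oxy]-2-methylpropyl]sulfonyl}-1-phenyl-1H-tetrazole, via sulfoxide 17 (not isolated)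
Conditions: (NH4)6Mo7O24·4H2O (catalytic), 30% H2O2, EtOH, 0 °C → rt
Reagents that add atoms: hydrogen peroxide, OO
Why: Molybdate-catalysed peroxide oxidation takes the sulfide through the sulfoxide to the sulfone under conditions that a primary silyl ether and the tetrazole tolerate.

Step 14
Reactants: 12 (13E)-labda-8,13-dien-15-al; 18 5-{[(2S)-3-[(tert-butyldimethylsilyl)oxy]-2-methylpropyl]sulfonyl}-1-phenyl-1H-tetrazole
Product: 19 tert-butyl{[(2R,3E,5E)-2,6-dimethyl-8-[(4aS,8aS)-2,5,5,8a-tetramethyl-3,4,4a,5,6,7,8,8a-octahydronaphthalen-1-yl]octa-3,5-dien-1-yl]oxy}dimethylsilane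
Conditions: 18 (1.3 equiv), KN(SiMe3)2, DME, −60 °C; then 12, −60 °C → rt
Reagents that add atoms: none
Why: Julia–Kocienski olefination, in which the potassium sulfonyl carbanion adds to the enal, the alkoxide undergoes Smiles transfer of the tetrazole and the sulfinate fragments antiperiplanar, the open transition state favoured by potassium in DME and the conjugated aldehyde both steering towards the E-olefin, while the β-stereocentre of the sulfone is not acidic and is carried through unchanged.

Step 15
Reactants: 19 the silyl ether from step 14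
Product: 20 (2R,3E,5E)-2,6-dimethyl-8-[(4aS,8aS)-2,5,5,8a-tetramethyl-3,4,4a,5,6,7,8,8a-octahydronaphthalen-1-yl]octa-3,5-dien-1-ol
Conditions: Bu4NF, THF, 0 °C → rt
Reagents that add atoms: none
Why: Fluoride cleaves the Si–O bond of the primary silyl ether under conditions to which the diene and the ring olefin are inert.

Step 16
Reactants: 20 (2R,3E,5E)-dienol from step 15
Product: 21 (2R,3E,5E)-2,6-dimethyl-8-[(4aS,8aS)-2,5,5,8a-tetramethyl-3,4,4a,5,6,7,8,8a-octahydronaphthalen-1-yl]octa-3,5-dienal
Conditions: Dess–Martin periodinane, NaHCO3, CH2Cl2, 0 °C; used crude at once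
Reagents that add atoms: none
Why: Dess–Martin oxidation under bicarbonate buffering is fast and close to neutral, so the α-stereocentre should not epimerise and the β,γ-olefin should not move into conjugation before the aldehyde is used.

Step 17
Reactants: 21 (2R,3E,5E)-dienal from step 16
Product: 22 (2R,3E,5E)-2,6-dimethyl-8-[(4aS,8aS)-2,5,5,8a-tetramethyl-3,4,4a,5,6,7,8,8a-octahydronaphthalen-1-yl]octa-3,5-dienoic acid (CNP0106052.1)
Conditions: NaClO2, NaH2PO4, 2-methyl-2-butene (large excess), t-BuOH/H2O, 0 °C → rt
Reagents that add atoms: sodium chlorite, [Na+].[O-]Cl=O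
Why: Pinnick oxidation, in which chlorous acid adds to the aldehyde and fragments to the acid and HOCl, the latter being trapped by 2-methyl-2-butene so that the diene and the tetrasubstituted olefin are spared and the weakly acidic buffer leaves C2′ untouched.

**Compound list**

1 | (2E,6E)-farnesol | CC(C)=CCC/C(C)=C/CC/C(C)=C/CO | starting material
2 | (2E,6E)-farnesyl bromide | CC(C)=CCC/C(C)=C/CC/C(C)=C/CBr | intermediate
3 | ethyl acetoacetate | CCOC(=O)CC(C)=O | starting material
4 | ethyl (4E,8E)-2-acetyl-5,9,13-trimethyltetradeca-4,8,12-trienoate (racemic at C2) | CC(C)=CCC/C(C)=C/CC/C(C)=C/CC(C(C)=O)C(=O)OCC | intermediate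
5 | (4E,8E)-2-acetyl-5,9,13-trimethyltetradeca-4,8,12-trienoic acid (β-keto acid, not isolated) | CC(C)=CCC/C(C)=C/CC/C(C)=C/CC(C(C)=O)C(=O)O | intermediate
6 | (5E,9E)-farnesylacetone | CC(C)=CCC/C(C)=C/CC/C(C)=C/CCC(C)=O | intermediate
7 | sclareol oxide (8α,13-epoxy-14,15-dinorlabd-12-ene) | CC1=CC[C@@H]2[C@@]3(C)CCCC(C)(C)[C@@H]3CC[C@@]2(C)O1 | intermediate
8 | 8α-hydroxy-14,15-dinorlabdan-13-one | CC(=O)CC[C@@H]1[C@@]2(C)CCCC(C)(C)[C@@H]2CC[C@@]1(C)O | intermediate
9 | ethyl (13E)-8α-hydroxylabd-13-en-15-oate | CCOC(=O)/C=C(\C)CC[C@@H]1[C@@]2(C)CCCC(C)(C)[C@@H]2CC[C@@]1(C)O | intermediate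
10 | ethyl (13E)-labda-8,13-dien-15-oate | CC1=C(CC/C(C)=C/C(=O)OCC)[C@@]2(C)CCCC(C)(C)[C@@H]2CC1 | intermediate
11 | (13E)-labda-8,13-dien-15-ol | CC1=C(CC/C(C)=C/CO)[C@@]2(C)CCCC(C)(C)[C@@H]2CC1 | intermediate
12 | (13E)-labda-8,13-dien-15-al | CC1=C(CC/C(C)=C/C=O)[C@@]2(C)CCCC(C)(C)[C@@H]2CC1 | intermediate
13 | methyl (S)-3-hydroxy-2-methylpropanoate | COC(=O)[C@@H](C)CO | starting material
14 | methyl (2S)-3-[(tert-butyldimethylsilyl)oxy]-2-methylpropanoate | COC(=O)[C@@H](C)CO[Si](C)(C)C(C)(C)C | intermediate
15 | (2R)-3-[(tert-butyldimethylsilyl)oxy]-2-methylpropan-1-ol | OC[C@@H](C)CO[Si](C)(C)C(C)(C)C | intermediate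
16 | 5-{[(2S)-3-[(tert-butyldimethylsilyl)oxy]-2-methylpropyl]sulfanyl}-1-phenyl-1H-tetrazole | c1ccccc1-n1nnnc1SC[C@@H](C)CO[Si](C)(C)C(C)(C)C | intermediate
17 | 5-{[(2S)-3-[(tert-butyldimethylsilyl)oxy]-2-methylpropyl]sulfinyl}-1-phenyl-1H-tetrazole (both sulfur epimers, not isolated) | c1ccccc1-n1nnnc1S(=O)C[C@@H](C)CO[Si](C)(C)C(C)(C)C | intermediate
18 | 5-{[(2S)-3-[(tert-butyldimethylsilyl)oxy]-2-methylpropyl]sulfonyl}-1-phenyl-1H-tetrazole | c1ccccc1-n1nnnc1S(=O)(=O)C[C@@H](C)CO[Si](C)(C)C(C)(C)C | intermediate
19 | tert-butyldimethylsilyl ether of the (2R,3E,5E)-dienol 20 | CC1=C(CC/C(C)=C/C=C/[C@@H](C)CO[Si](C)(C)C(C)(C)C)[C@@]2(C)CCCC(C)(C)[C@@H]2CC1 | intermediate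
20 | (2R,3E,5E)-2,6-dimethyl-8-[(4aS,8aS)-2,5,5,8a-tetramethyl-3,4,4a,5,6,7,8,8a-octahydronaphthalen-1-yl]octa-3,5-dien-1-ol | CC1=C(CC/C(C)=C/C=C/[C@@H](C)CO)[C@@]2(C)CCCC(C)(C)[C@@H]2CC1 | intermediate
21 | (2R,3E,5E)-2,6-dimethyl-8-[(4aS,8aS)-2,5,5,8a-tetramethyl-3,4,4a,5,6,7,8,8a-octahydronaphthalen-1-yl]octa-3,5-dienal | CC1=C(CC/C(C)=C/C=C/[C@@H](C)C=O)[C@@]2(C)CCCC(C)(C)[C@@H]2CC1 | intermediate
22 | (2R,3E,5E)-2,6-dimethyl-8-[(4aS,8aS)-2,5,5,8a-tetramethyl-3,4,4a,5,6,7,8,8a-octahydronaphthalen-1-yl]octa-3,5-dienoic acid | CC1=C(CC/C(C)=C/C=C/[C@@H](C)C(=O)O)[C@@]2(C)CCCC(C)(C)[C@@H]2CC1 | target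

**Step count and weak points**

Total: 17 steps. Longest linear sequence: 13 steps (steps 1–9 and 14–17); the sulfone branch is 4 steps (10–13).

Step 4. The hydrophobic ketone may partition poorly into the enzyme, and the cascade may stop after ring A through early proton loss, so conversion to the bicyclic enol ether could stay low. The fallback sets out from 6 and runs the cyclization with fluorosulfonic acid in 2-nitropropane at −78 °C (quench with Et3N), a known superacid cyclization of farnesylacetone. It gives the racemate, that is 7 together with its mirror image ent-sclareol oxide F1. The enantiomers are then parted by preparative chromatography on a polysaccharide chiral stationary phase, and the route is rejoined at 7.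

Step 7. Proton loss from the C8 cation may not be regioselective, or the HI formed may scramble the 13E geometry of the enoate. The fallback sets out from 9 and separates elimination from olefin placement. Kinetic elimination with SOCl2 and pyridine in CH2Cl2 at −78 °C should give the exocyclic olefin ethyl (13E)-labda-8(17),13-dien-15-oate F2, accompanied by the endocyclic isomer ethyl (13E)-labda-7,13-dien-15-oate F3. The crude olefin mixture is then equilibrated through the tertiary C8 cation with a sulfonic acid resin in CH2Cl2 at rt. Residual trisubstituted isomer is removed on AgNO3-impregnated silica, and the route is rejoined at 10.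

Step 14. E-selectivity may erode in the addition of a β-branched sulfonyl carbanion to a conjugated aldehyde, and the carbanion may instead deprotonate the enal at its γ-positions. The fallback inverts the polarity of the coupling and sets out from 11 and 15. Alcohol 11 is converted with PBr3 in Et2O at 0 °C into the allylic bromide (2E)-1-bromo-3-methyl-5-[(4aS,8aS)-2,5,5,8a-tetramethyl-3,4,4a,5,6,7,8,8a-octahydronaphthalen-1-yl]pent-2-ene F4. Bromide F4 is quaternised with PBu3 in MeCN to the allylic tributylphosphonium bromide F5. Alcohol 15 is oxidised with Dess–Martin periodinane (NaHCO3, CH2Cl2) to (2S)-3-[(tert-butyldimethylsilyl)oxy]-2-methylpropanal F6. The ylide from F5 (n-BuLi, THF, −78 °C) is condensed with F6 in a Wittig reaction; allylic tributylphosphonium ylides are known to give (E)-1,3-dienes with retention of the existing trisubstituted olefin. The route is rejoined at 19.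

**Further compounds**

F1 | step 4 | ent-sclareol oxide, (4aS,6aR,10aR,10bS)-enantiomer of 7 | CC1=CC[C@H]2[C@]3(C)CCCC(C)(C)[C@H]3CC[C@]2(C)O1
F2 | step 7 | ethyl (13E)-labda-8(17),13-dien-15-oate [ethyl (2E)-3-methyl-5-[(1S,4aS,8aS)-5,5,8a-trimethyl-2-methylidenedecahydronaphthalen-1-yl]pent-2-enoate] | CCOC(=O)/C=C(\C)CC[C@@H]1[C@@]2(C)CCCC(C)(C)[C@@H]2CCC1=C
F3 | step 7 | ethyl (13E)-labda-7,13-dien-15-oate [ethyl (2E)-3-methyl-5-[(1S,4aS,8aS)-2,5,5,8a-tetramethyl-1,4,4a,5,6,7,8,8a-octahydronaphthalen-1-yl]pent-2-enoate] | CCOC(=O)/C=C(\C)CC[C@@H]1[C@@]2(C)CCCC(C)(C)[C@@H]2CC=C1C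
F4 | step 14 | (2E)-1-bromo-3-methyl-5-[(4aS,8aS)-2,5,5,8a-tetramethyl-3,4,4a,5,6,7,8,8a-octahydronaphthalen-1-yl]pent-2-ene | CC1=C(CC/C(C)=C/CBr)[C@@]2(C)CCCC(C)(C)[C@@H]2CC1
F5 | step 14 | tributyl{(2E)-3-methyl-5-[(4aS,8aS)-2,5,5,8a-tetramethyl-3,4,4a,5,6,7,8,8a-octahydronaphthalen-1-yl]pent-2-en-1-yl}phosphonium bromide | CC1=C(CC/C(C)=C/C[P+](CCCC)(CCCC)CCCC)[C@@]2(C)CCCC(C)(C)[C@@H]2CC1.[Br-]
F6 | step 14 | (2S)-3-[(tert-butyldimethylsilyl)oxy]-2-methylpropanal | O=C[C@@H](C)CO[Si](C)(C)C(C)(C)C
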